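The two halves derive from one monomer, 1H-isochromenone 20, whose pyran ring (O2, C1, C8a, C4a, C4, C3) is cut across C4–C4a and C1–O2. The carbocycle carries C8=O, so C4a is the β-carbon of an enone and C1 sits on its α-carbon. Chloro-enone 14 (Cl on C4a, CH2Ts on C8a) is therefore a 1,3-bis-electrophile, and the enolate of methyl ketone 17 supplies O2–C3–C4. One operation joins them by vinylic substitution, sulfinate loss and oxa-6π ring closure. C6 and C7 come from a CBS desymmetrisation. The halves are united by Knoevenagel condensation at C5.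

Key step: step 11

Remark on numbering: locants of the 1H-isochromene skeleton (C1, O2, C3, C4, C4a, C5–C8, C8a) are also used for the corresponding atoms of all precursors; primed locants denote the 6-hydroxy half. "Silyl orsellinate" means the 2-methyl-4,6-bis(triisopropylsilyloxy)benzoate ester.
Assumption: epoxide 10 is carried on as a mixture of epoxide diastereomers (both give dione 11), so its SMILES leaves the two epoxide carbons undefined; 13 is drawn as one enol tautomer, and aldol adduct 25 is a mixture at its two new sp3 centres.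

Step 1
Reactants: 1 orsellinic acid (2,4-dihydroxy-6-methylbenzoic acid)
Product: 3 2-methyl-4,6-bis(triisopropylsilyloxy)benzoic acid, via silyl ester 2 (not isolated)
Conditions: TIPSOTf (3.3 equiv), 2,6-lutidine, CH2Cl2, 0 °C → rt; then AcOH/THF/H2O, rt
Reagents that add atoms: triisopropylsilyl trifluoromethanesulfonate, CC(C)[Si](OS(=O)(=O)C(F)(F)F)(C(C)C)C(C)C
Why: Exhaustive O-silylation followed by selective hydrolysis of the labile silyl ester should leave the two aryl silyl ethers, which mask the phenols through all later oxidations and base treatments (silyl protection, no stereocentre).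

Step 2
Reactants: 4 2-methylcyclohexane-1,3-dione; 3 2-methyl-4,6-bis(triisopropylsilyloxy)benzoic acid
Product: 5 1-methyl-2,6-dioxocyclohexyl silyl orsellinate (achiral)
Conditions: PhI(OAc)2 (1.1 equiv), 3 (2.2 equiv), PhCl, 40 °C, reduced pressure (AcOH distilled off); then 4, CH2Cl2, 0 °C → rt
Reagents that add atoms: none
Why: Ligand exchange gives the bis(aroyloxy) trivalent iodine reagent, the enol of 4 binds to iodine and the carboxylate is delivered to the methyl-bearing carbon with loss of iodobenzene (oxidative α-acyloxylation of a 2-substituted 1,3-dione), so the hindered acid reacts through its oxygen and not through its shielded carbonyl carbon.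

Step 3
Reactants: 5 1-methyl-2,6-dioxocyclohexyl silyl orsellinate
Product: 6 (1R,2R)-2-hydroxy-1-methyl-6-oxocyclohexyl silyl orsellinate
Conditions: (S)-2-methyl-CBS-oxazaborolidine (0.3 equiv), BH3·SMe2 (0.6 equiv), THF, −40 °C
Reagents that add atoms: none
Why: Corey–Bakshi–Shibata desymmetrisation, in which the catalyst should deliver hydride to the Si face of one of the two enantiotopic carbonyl groups, anti to the large axial aroyloxy group, so that the carbinol centre (6R) and the now stereogenic quaternary carbon (7R) are set together with the hydroxyl cis to the ester oxygen.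

Step 4
Reactants: 6 (1R,2R)-2-hydroxy-1-methyl-6-oxocyclohexyl silyl orsellinate
Product: 7 (1R,2R)-1-methyl-6-oxo-2-(triethylsilyloxy)cyclohexyl silyl orsellinate
Conditions: TESOTf, 2,6-lutidine, CH2Cl2, −78 °C
Reagents that add atoms: triethylsilyl trifluoromethanesulfonate, CC[Si](CC)(CC)OS(=O)(=O)C(F)(F)F
Why: Silyl ether formation at low temperature with a non-nucleophilic base should cap the hindered secondary alcohol before the neighbouring aryl ester can migrate, leaving both stereocentres untouched.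

Step 5
Reactants: 7 (1R,2R)-1-methyl-6-oxo-2-(triethylsilyloxy)cyclohexyl silyl orsellinate
Product: 9 (1R,6R)-1-methyl-2-oxo-6-(triethylsilyloxy)cyclohex-3-en-1-yl silyl orsellinate, via silyl enol ether 8 (not isolated)
Conditions: TMSOTf, Et3N, CH2Cl2, 0 °C; then Pd(OAc)2 (1.05 equiv), MeCN, rt
Reagents that add atoms: none
Why: Saegusa–Ito dehydrogenation, in which enolisation can only occur towards C8a because C7 is quaternary, and β-hydride elimination from the palladium enolate gives the C8a=C4a enone.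

Step 6
Reactants: 9 (1R,6R)-1-methyl-2-oxo-6-(triethylsilyloxy)cyclohex-3-en-1-yl silyl orsellinate
Product: 10 (1R,6R)-3,4-epoxy-1-methyl-2-oxo-6-(triethylsilyloxy)cyclohexyl silyl orsellinate (epoxide diastereomers)
Conditions: t-BuOOH (in decane), DBU, CH2Cl2, 0 °C → rt
Reagents that add atoms: tert-butyl hydroperoxide, CC(C)(C)OO
Why: Weitz–Scheffer nucleophilic epoxidation, in which the peroxide anion adds to the unhindered β-carbon C4a and the enolate closes onto oxygen, placing at C4a the oxygen needed for the 1,3-dione; the epoxide configuration is irrelevant.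

Step 7
Reactants: 10 (1R,6R)-3,4-epoxy-1-methyl-2-oxo-6-(triethylsilyloxy)cyclohexyl silyl orsellinate
Product: 11 (1R,2R)-1-methyl-4,6-dioxo-2-(triethylsilyloxy)cyclohexyl silyl orsellinate
Conditions: Pd(PPh3)4 (5 mol %), dppe (5 mol %), toluene, 80 °C
Reagents that add atoms: none
Why: Palladium-catalysed isomerisation of an α,β-epoxy ketone to a β-diketone (opening of the α-C–O bond by zerovalent palladium, then β-hydride elimination from the carbinol carbon), which converges both epoxide isomers on the dione.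

Step 8
Reactants: 11 (1R,2R)-1-methyl-4,6-dioxo-2-(triethylsilyloxy)cyclohexyl silyl orsellinate
Product: 13 (1R,2R)-1-methyl-4,6-dioxo-5-(tosylmethyl)-2-(triethylsilyloxy)cyclohexyl silyl orsellinate (enolised), via methylene dione 12 (not isolated)
Conditions: aq. HCHO, TolSO2Na, AcOH (1.1 equiv), THF/H2O, 0 °C → rt
Reagents that add atoms: formaldehyde, C=O; sodium p-toluenesulfinate, [Na+].[O-]S(=O)c1ccc(C)cc1
Why: Knoevenagel condensation with formaldehyde gives the 2-methylene dione, which the soft sulfinate should trap at once by conjugate addition (three-component sulfonylmethylation), installing C1 with a group that resists SN2 attack yet leaves readily by E1cB.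

Step 9
Reactants: 13 (1R,2R)-1-methyl-4,6-dioxo-5-(tosylmethyl)-2-(triethylsilyloxy)cyclohexyl silyl orsellinate
Product: 14 (1R,6R)-4-chloro-1-methyl-2-oxo-3-(tosylmethyl)-6-(triethylsilyloxy)cyclohex-3-en-1-yl silyl orsellinate
Conditions: PPh3, CCl4, MeCN, rt
Reagents that add atoms: tetrachloromethane, ClC(Cl)(Cl)Cl
Why: Conversion of an enolised 1,3-dione into a β-chloro enone through an enol phosphonium salt, in which chloride should add to C4a, the carbonyl carbon remote from the quaternary centre, because attack at C8 is neopentyl-like; the neutral conditions spare the silyl ethers and the sulfone.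

Step 10
Reactants: 15 (tert-butyldimethylsilyloxy)acetaldehyde; 16 1-(triphenylphosphoranylidene)propan-2-one
Product: 17 (E)-5-(tert-butyldimethylsilyloxy)pent-3-en-2-one
Conditions: CH2Cl2, rt
Reagents that add atoms: none
Why: Wittig olefination with a ketone-stabilised ylide, which should give the (E)-enone selectively.

Step 11
Reactants: 14 (1R,6R)-4-chloro-1-methyl-2-oxo-3-(tosylmethyl)-6-(triethylsilyloxy)cyclohex-3-en-1-yl silyl orsellinate; 17 (E)-5-(tert-butyldimethylsilyloxy)pent-3-en-2-one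
Product: 20 (6R,7R)-3-[(E)-3-(tert-butyldimethylsilyloxy)prop-1-enyl]-7-methyl-8-oxo-6-(triethylsilyloxy)-5,6,7,8-tetrahydro-1H-isochromen-7-yl silyl orsellinate, via diketone 18 (not isolated), via oxatriene 19 (not isolated)
Conditions: 17 (2.2 equiv), LiN(SiMe3)2 (2.2 equiv), THF, −78 °C; then 14, −78 °C → rt
Reagents that add atoms: none
Why: Proposed new method: the cross-conjugated lithium enolate of 17 (kinetic deprotonation at CH3) should attack C4a of 14, the β-carbon of a vinylogous acyl chloride, and expel chloride (addition–elimination, C4–C4a), after which a second equivalent of enolate deprotonates the doubly activated C4–H of 18 and the dienolate loses p-toluenesulfinate from C1 by 1,4-elimination to give 1-oxatriene 19. The (Z)-isomer of 19, reached by equilibration through the dienolate, closes by thermal disrotatory oxa-6π electrocyclisation (C1–O2) to the 2H-pyran ring. The closest known reaction types are the vinylic substitution of β-halo enones by enolates and the Knoevenagel/oxa-6π formal [3+3] annulation of 1,3-dicarbonyl compounds with enals. No stereocentre is created, and C6 and C7 are not at risk because C7 is quaternary and the C6 oxygen is silylated. The selectivity needed is C-attack at C4a and O-attack at C1: the sulfone is inert to direct displacement, so C1 becomes electrophilic only once the C–C bond exists, and addition to C8=O is blocked by the adjacent quaternary C7. Ring closure should be irreversible because it forms the push–pull dienyl ether–enone chromophore.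

Step 12
Reactants: 20 (6R,7R)-3-[(E)-3-(tert-butyldimethylsilyloxy)prop-1-enyl]-7-methyl-8-oxo-6-(triethylsilyloxy)-5,6,7,8-tetrahydro-1H-isochromen-7-yl silyl orsellinate
Product: 21 (6R,7R)-6-hydroxy-3-[(E)-3-hydroxyprop-1-enyl]-7-methyl-8-oxo-5,6,7,8-tetrahydro-1H-isochromen-7-yl silyl orsellinate
Conditions: HF·pyridine, pyridine, THF, 0 °C → rt
Reagents that add atoms: none
Why: Buffered acidic fluoride should cleave the two alkyl silyl ethers (secondary TES, primary allylic TBS) much faster than the hindered aryl TIPS ethers (selective desilylation).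

Step 13
Reactants: 21 (6R,7R)-6-hydroxy-3-[(E)-3-hydroxyprop-1-enyl]-7-methyl-8-oxo-5,6,7,8-tetrahydro-1H-isochromen-7-yl silyl orsellinate
Product: 22 (6R,7R)-3-[(E)-3-acetoxyprop-1-enyl]-6-hydroxy-7-methyl-8-oxo-5,6,7,8-tetrahydro-1H-isochromen-7-yl silyl orsellinate
Conditions: AcCl (1.05 equiv), 2,4,6-collidine, CH2Cl2, −78 °C
Reagents that add atoms: acetyl chloride, CC(=O)Cl
Why: Chemoselective acetylation, since the unhindered primary allylic alcohol should react far faster than the secondary C6 hydroxyl next to the quaternary centre.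

Step 14
Reactants: 22 (6R,7R)-3-[(E)-3-acetoxyprop-1-enyl]-6-hydroxy-7-methyl-8-oxo-5,6,7,8-tetrahydro-1H-isochromen-7-yl silyl orsellinate
Product: 23 (7R)-3-[(E)-3-acetoxyprop-1-enyl]-7-methyl-6,8-dioxo-5,6,7,8-tetrahydro-1H-isochromen-7-yl silyl orsellinate
Conditions: Dess–Martin periodinane, pyridine, CH2Cl2, 0 °C → rt
Reagents that add atoms: none
Why: Dess–Martin oxidation of the secondary alcohol under buffered conditions should give the 6,8-dione and make C5 a doubly activated methylene, while the quaternary C7 centre cannot epimerise.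

Step 15
Reactants: 21 (6R,7R)-6-hydroxy-3-[(E)-3-hydroxyprop-1-enyl]-7-methyl-8-oxo-5,6,7,8-tetrahydro-1H-isochromen-7-yl silyl orsellinate
Product: 24 (6R,7R)-6-hydroxy-7-methyl-8-oxo-3-[(E)-3-oxoprop-1-enyl]-5,6,7,8-tetrahydro-1H-isochromen-7-yl silyl orsellinate
Conditions: MnO2, CH2Cl2, rt
Reagents that add atoms: none
Why: MnO2 oxidation is selective for the allylic primary alcohol and should leave the non-allylic C6 hydroxyl untouched, giving the (E)-enal of the hydroxy half.

Step 16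
Reactants: 23 (7R)-3-[(E)-3-acetoxyprop-1-enyl]-7-methyl-6,8-dioxo-5,6,7,8-tetrahydro-1H-isochromen-7-yl silyl orsellinate; 24 (6R,7R)-6-hydroxy-7-methyl-8-oxo-3-[(E)-3-oxoprop-1-enyl]-5,6,7,8-tetrahydro-1H-isochromen-7-yl silyl orsellinate
Product: 26 tetrakis-O-triisopropylsilyl ether of the target (all four phenols silylated), via aldol adduct 25 (not isolated)
Conditions: ethylenediammonium diacetate (20 mol %), 4 Å molecular sieves, CH2Cl2, 0 °C → rt
Reagents that add atoms: none
Why: Knoevenagel condensation in which only 23 has an acidic methylene (C5, flanked by C6=O and the vinylogous C8=O) and only 24 has an aldehyde, so the crossed reaction is the only one open, and reversible addition–elimination should lead to the (5Z)-alkylidene whose chain lies beside C6=O and away from the peri hydrogen on C4, the C10=C11 geometry being carried over from 24.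

Step 17
Reactants: 26 tetrakis-O-triisopropylsilyl ether of the target
Product: 27 target, (7R)-3-[(E)-3-acetoxyprop-1-enyl]-5-[(Z,2E)-3-{(6R,7R)-7-(2,4-dihydroxy-6-methylbenzoyloxy)-6-hydroxy-7-methyl-8-oxo-5,6,7,8-tetrahydro-1H-isochromen-3-yl}prop-2-enylidene]-7-methyl-6,8-dioxo-5,6,7,8-tetrahydro-1H-isochromen-7-yl 2,4-dihydroxy-6-methylbenzoate
Conditions: Bu4NF, AcOH (1:1), THF, 0 °C
Reagents that add atoms: none
Why: Acetic acid-buffered fluoride should remove the four aryl silyl ethers while leaving the allylic acetate, the hindered aryl esters and the base-sensitive acyloxy dione intact (global desilylation).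

Compound list
1 | orsellinic acid (2,4-dihydroxy-6-methylbenzoic acid) | Cc1cc(O)cc(O)c1C(=O)O | starting material
2 | triisopropylsilyl 2-methyl-4,6-bis(triisopropylsilyloxy)benzoate | Cc1cc(O[Si](C(C)C)(C(C)C)C(C)C)cc(O[Si](C(C)C)(C(C)C)C(C)C)c1C(=O)O[Si](C(C)C)(C(C)C)C(C)C | intermediate
3 | 2-methyl-4,6-bis(triisopropylsilyloxy)benzoic acid | Cc1cc(O[Si](C(C)C)(C(C)C)C(C)C)cc(O[Si](C(C)C)(C(C)C)C(C)C)c1C(=O)O | intermediate
4 | 2-methylcyclohexane-1,3-dione | CC1C(=O)CCCC1=O | starting material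
5 | 1-methyl-2,6-dioxocyclohexyl 2-methyl-4,6-bis(triisopropylsilyloxy)benzoate | O=C1CCCC(=O)C1(C)OC(=O)c1c(C)cc(O[Si](C(C)C)(C(C)C)C(C)C)cc1O[Si](C(C)C)(C(C)C)C(C)C | intermediate
6 | (1R,2R)-2-hydroxy-1-methyl-6-oxocyclohexyl 2-methyl-4,6-bis(triisopropylsilyloxy)benzoate | O=C1[C@](C)(OC(=O)c2c(C)cc(O[Si](C(C)C)(C(C)C)C(C)C)cc2O[Si](C(C)C)(C(C)C)C(C)C)[C@H](O)CCC1 | intermediate
7 | (1R,2R)-1-methyl-6-oxo-2-(triethylsilyloxy)cyclohexyl 2-methyl-4,6-bis(triisopropylsilyloxy)benzoate | O=C1[C@](C)(OC(=O)c2c(C)cc(O[Si](C(C)C)(C(C)C)C(C)C)cc2O[Si](C(C)C)(C(C)C)C(C)C)[C@H](O[Si](CC)(CC)CC)CCC1 | intermediate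
8 | (1R,6R)-1-methyl-6-(triethylsilyloxy)-2-(trimethylsilyloxy)cyclohex-2-en-1-yl 2-methyl-4,6-bis(triisopropylsilyloxy)benzoate | C1=C(O[Si](C)(C)C)[C@](C)(OC(=O)c2c(C)cc(O[Si](C(C)C)(C(C)C)C(C)C)cc2O[Si](C(C)C)(C(C)C)C(C)C)[C@H](O[Si](CC)(CC)CC)CC1 | intermediate
9 | (1R,6R)-1-methyl-2-oxo-6-(triethylsilyloxy)cyclohex-3-en-1-yl 2-methyl-4,6-bis(triisopropylsilyloxy)benzoate | O=C1[C@](C)(OC(=O)c2c(C)cc(O[Si](C(C)C)(C(C)C)C(C)C)cc2O[Si](C(C)C)(C(C)C)C(C)C)[C@H](O[Si](CC)(CC)CC)CC=C1 | intermediate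
10 | (1R,6R)-3,4-epoxy-1-methyl-2-oxo-6-(triethylsilyloxy)cyclohexyl 2-methyl-4,6-bis(triisopropylsilyloxy)benzoate, epoxide diastereomers | O=C1[C@](C)(OC(=O)c2c(C)cc(O[Si](C(C)C)(C(C)C)C(C)C)cc2O[Si](C(C)C)(C(C)C)C(C)C)[C@H](O[Si](CC)(CC)CC)CC2OC12 | intermediate
11 | (1R,2R)-1-methyl-4,6-dioxo-2-(triethylsilyloxy)cyclohexyl 2-methyl-4,6-bis(triisopropylsilyloxy)benzoate | O=C1[C@](C)(OC(=O)c2c(C)cc(O[Si](C(C)C)(C(C)C)C(C)C)cc2O[Si](C(C)C)(C(C)C)C(C)C)[C@H](O[Si](CC)(CC)CC)CC(=O)C1 | intermediate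
12 | (1R,2R)-1-methyl-5-methylidene-4,6-dioxo-2-(triethylsilyloxy)cyclohexyl 2-methyl-4,6-bis(triisopropylsilyloxy)benzoate | O=C1[C@](C)(OC(=O)c2c(C)cc(O[Si](C(C)C)(C(C)C)C(C)C)cc2O[Si](C(C)C)(C(C)C)C(C)C)[C@H](O[Si](CC)(CC)CC)CC(=O)C1=C | intermediate
13 | (1R,2R)-1-methyl-4,6-dioxo-5-(tosylmethyl)-2-(triethylsilyloxy)cyclohexyl 2-methyl-4,6-bis(triisopropylsilyloxy)benzoate, drawn as the 4-enol | O=C1[C@](C)(OC(=O)c2c(C)cc(O[Si](C(C)C)(C(C)C)C(C)C)cc2O[Si](C(C)C)(C(C)C)C(C)C)[C@H](O[Si](CC)(CC)CC)CC(O)=C1CS(=O)(=O)c1ccc(C)cc1 | intermediate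
14 | (1R,6R)-4-chloro-1-methyl-2-oxo-3-(tosylmethyl)-6-(triethylsilyloxy)cyclohex-3-en-1-yl 2-methyl-4,6-bis(triisopropylsilyloxy)benzoate | O=C1[C@](C)(OC(=O)c2c(C)cc(O[Si](C(C)C)(C(C)C)C(C)C)cc2O[Si](C(C)C)(C(C)C)C(C)C)[C@H](O[Si](CC)(CC)CC)CC(Cl)=C1CS(=O)(=O)c1ccc(C)cc1 | intermediate
15 | (tert-butyldimethylsilyloxy)acetaldehyde | O=CCO[Si](C)(C)C(C)(C)C | starting material
16 | 1-(triphenylphosphoranylidene)propan-2-one | CC(=O)C=P(c1ccccc1)(c1ccccc1)c1ccccc1 | starting material
17 | (E)-5-(tert-butyldimethylsilyloxy)pent-3-en-2-one | CC(=O)/C=C/CO[Si](C)(C)C(C)(C)C | intermediate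
18 | (1R,6R)-4-[(E)-5-(tert-butyldimethylsilyloxy)-2-oxopent-3-enyl]-1-methyl-2-oxo-3-(tosylmethyl)-6-(triethylsilyloxy)cyclohex-3-en-1-yl 2-methyl-4,6-bis(triisopropylsilyloxy)benzoate | CC(C)(C)[Si](C)(C)OC/C=C/C(=O)CC1=C(CS(=O)(=O)c2ccc(C)cc2)C(=O)[C@](C)(OC(=O)c2c(C)cc(O[Si](C(C)C)(C(C)C)C(C)C)cc2O[Si](C(C)C)(C(C)C)C(C)C)[C@H](O[Si](CC)(CC)CC)C1 | intermediate
19 | (1R,6R)-4-[(1Z,3E)-5-(tert-butyldimethylsilyloxy)-2-oxopent-3-enylidene]-1-methyl-3-methylidene-2-oxo-6-(triethylsilyloxy)cyclohexyl 2-methyl-4,6-bis(triisopropylsilyloxy)benzoate | CC(C)(C)[Si](C)(C)OC/C=C/C(=O)/C=C1\C(=C)C(=O)[C@](C)(OC(=O)c2c(C)cc(O[Si](C(C)C)(C(C)C)C(C)C)cc2O[Si](C(C)C)(C(C)C)C(C)C)[C@H](O[Si](CC)(CC)CC)C1 | intermediate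
20 | (6R,7R)-3-[(E)-3-(tert-butyldimethylsilyloxy)prop-1-enyl]-7-methyl-8-oxo-6-(triethylsilyloxy)-5,6,7,8-tetrahydro-1H-isochromen-7-yl 2-methyl-4,6-bis(triisopropylsilyloxy)benzoate | CC(C)(C)[Si](C)(C)OC/C=C/C1=CC2=C(CO1)C(=O)[C@](C)(OC(=O)c1c(C)cc(O[Si](C(C)C)(C(C)C)C(C)C)cc1O[Si](C(C)C)(C(C)C)C(C)C)[C@H](O[Si](CC)(CC)CC)C2 | intermediate
21 | (6R,7R)-6-hydroxy-3-[(E)-3-hydroxyprop-1-enyl]-7-methyl-8-oxo-5,6,7,8-tetrahydro-1H-isochromen-7-yl 2-methyl-4,6-bis(triisopropylsilyloxy)benzoate | OC/C=C/C1=CC2=C(CO1)C(=O)[C@](C)(OC(=O)c1c(C)cc(O[Si](C(C)C)(C(C)C)C(C)C)cc1O[Si](C(C)C)(C(C)C)C(C)C)[C@H](O)C2 | intermediate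
22 | (6R,7R)-3-[(E)-3-acetoxyprop-1-enyl]-6-hydroxy-7-methyl-8-oxo-5,6,7,8-tetrahydro-1H-isochromen-7-yl 2-methyl-4,6-bis(triisopropylsilyloxy)benzoate | CC(=O)OC/C=C/C1=CC2=C(CO1)C(=O)[C@](C)(OC(=O)c1c(C)cc(O[Si](C(C)C)(C(C)C)C(C)C)cc1O[Si](C(C)C)(C(C)C)C(C)C)[C@H](O)C2 | intermediate
23 | (7R)-3-[(E)-3-acetoxyprop-1-enyl]-7-methyl-6,8-dioxo-5,6,7,8-tetrahydro-1H-isochromen-7-yl 2-methyl-4,6-bis(triisopropylsilyloxy)benzoate | CC(=O)OC/C=C/C1=CC2=C(CO1)C(=O)[C@](C)(OC(=O)c1c(C)cc(O[Si](C(C)C)(C(C)C)C(C)C)cc1O[Si](C(C)C)(C(C)C)C(C)C)C(=O)C2 | intermediate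
24 | (6R,7R)-6-hydroxy-7-methyl-8-oxo-3-[(E)-3-oxoprop-1-enyl]-5,6,7,8-tetrahydro-1H-isochromen-7-yl 2-methyl-4,6-bis(triisopropylsilyloxy)benzoate | O=C/C=C/C1=CC2=C(CO1)C(=O)[C@](C)(OC(=O)c1c(C)cc(O[Si](C(C)C)(C(C)C)C(C)C)cc1O[Si](C(C)C)(C(C)C)C(C)C)[C@H](O)C2 | intermediate
25 | aldol adduct of 23 (through C5) with the aldehyde carbon of 24, a β-hydroxy ketone, mixture at C5 and the carbinol carbon | CC(=O)OC/C=C/C1=CC2=C(CO1)C(=O)[C@](C)(OC(=O)c1c(C)cc(O[Si](C(C)C)(C(C)C)C(C)C)cc1O[Si](C(C)C)(C(C)C)C(C)C)C(=O)C2C(O)/C=C/C1=CC2=C(CO1)C(=O)[C@](C)(OC(=O)c1c(C)cc(O[Si](C(C)C)(C(C)C)C(C)C)cc1O[Si](C(C)C)(C(C)C)C(C)C)[C@H](O)C2 | intermediate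
26 | tetrakis-O-triisopropylsilyl ether of the target, (5Z)-alkylidene, (7R) and (6'R,7'R) | CC(=O)OC/C=C/C1=CC2=C(CO1)C(=O)[C@](C)(OC(=O)c1c(C)cc(O[Si](C(C)C)(C(C)C)C(C)C)cc1O[Si](C(C)C)(C(C)C)C(C)C)C(=O)/C2=C\C=C\C1=CC2=C(CO1)C(=O)[C@](C)(OC(=O)c1c(C)cc(O[Si](C(C)C)(C(C)C)C(C)C)cc1O[Si](C(C)C)(C(C)C)C(C)C)[C@H](O)C2 | intermediate
27 | CNP0239166.2, (7R)-3-[(E)-3-acetoxyprop-1-enyl]-5-[(Z,2E)-3-{(6R,7R)-7-(2,4-dihydroxy-6-methylbenzoyloxy)-6-hydroxy-7-methyl-8-oxo-5,6,7,8-tetrahydro-1H-isochromen-3-yl}prop-2-enylidene]-7-methyl-6,8-dioxo-5,6,7,8-tetrahydro-1H-isochromen-7-yl 2,4-dihydroxy-6-methylbenzoate | CC(=O)OC/C=C/C1=CC2=C(CO1)C(=O)[C@](C)(OC(=O)c1c(C)cc(O)cc1O)C(=O)/C2=C\C=C\C1=CC2=C(CO1)C(=O)[C@](C)(OC(=O)c1c(C)cc(O)cc1O)[C@H](O)C2 | target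

Total step count: 17. Longest linear sequence: 15 steps (1, 2, 3, 4, 5, 6, 7, 8, 9, 11, 12, 13, 14, 16, 17).

Steps most likely to fail

Step 11 (proposed new method). The enolate may act as a base on 14 at C5, which would be followed by loss of the C6 silyloxy group, or the substitution at the fully substituted chloro-alkene carbon may be too slow, so that material is diverted before the C–C bond forms. The fallback sets out from 14 and returns at 20, making the same two bonds in separate, known operations. Sonogashira coupling of 14 (PdCl2(PPh3)2, CuI, Et3N, THF) with (E)-tert-butyldimethyl(pent-2-en-4-ynyloxy)silane F1, made from commercial (E)-pent-2-en-4-yn-1-ol with TBSCl and imidazole, would form the C4–C4a bond and give the dienynone F2. Gold-catalysed hydration (Ph3PAuNTf2, wet dioxane) should place oxygen on C3, the alkyne carbon remote from the enone, and give diketone 18 as an isolated compound. Treatment of 18 with DBU in THF would then trigger the 1,4-elimination of sulfinate and the oxa-6π closure through 19 to 20.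

Step 16. Conjugate instead of carbonyl addition to the dienal, amine-induced retro-Claisen opening of the acyloxy dione, or incomplete equilibration of the alkylidene geometry may erode the union. The fallback sets out from 23 and 24 and returns at 26 by a directed aldol reaction followed by a separate elimination. Compound 23 would be converted (TMSOTf, Et3N) into its C6 trimethylsilyl dienol ether F3, which undergoes a Mukaiyama aldol addition to 24 (BF3·OEt2, CH2Cl2, −78 °C) to give aldol adduct 25 as an isolated compound. The unhindered allylic carbinol of 25 would then be converted with MsCl and Et3N at −40 °C into the mesylate F4, and E1cB elimination with DBU should give 26.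

Step 2. Carbon–oxygen bond formation at a fully substituted carbon with a di-ortho-substituted carboxylate may be slow, and residual acetate or oxidation of the electron-rich arene may compete. The fallback sets out from 4 and returns at 5 by forming the acyl–oxygen bond instead. Compound 4 would be hydroxylated with dimethyldioxirane in acetone to 2-hydroxy-2-methylcyclohexane-1,3-dione F5. Acid 3 would be converted under neutral conditions (1-chloro-N,N,2-trimethylpropenylamine, CH2Cl2) into 2-methyl-4,6-bis(triisopropylsilyloxy)benzoyl chloride F6. F5 would then be acylated by F6 through the unhindered acylium ion (AgOTf, 2,6-di-tert-butylpyridine, CH2Cl2) to give 5.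

Further compounds
F1 | step 11 | (E)-tert-butyldimethyl(pent-2-en-4-ynyloxy)silane | C#C/C=C/CO[Si](C)(C)C(C)(C)C
F2 | step 11 | (1R,6R)-4-[(E)-5-(tert-butyldimethylsilyloxy)pent-3-en-1-ynyl]-1-methyl-2-oxo-3-(tosylmethyl)-6-(triethylsilyloxy)cyclohex-3-en-1-yl 2-methyl-4,6-bis(triisopropylsilyloxy)benzoate | CC(C)(C)[Si](C)(C)OC/C=C/C#CC1=C(CS(=O)(=O)c2ccc(C)cc2)C(=O)[C@](C)(OC(=O)c2c(C)cc(O[Si](C(C)C)(C(C)C)C(C)C)cc2O[Si](C(C)C)(C(C)C)C(C)C)[C@H](O[Si](CC)(CC)CC)C1
F3 | step 16 | (7R)-3-[(E)-3-acetoxyprop-1-enyl]-7-methyl-8-oxo-6-(trimethylsilyloxy)-7,8-dihydro-1H-isochromen-7-yl 2-methyl-4,6-bis(triisopropylsilyloxy)benzoate | CC(=O)OC/C=C/C1=CC2=C(CO1)C(=O)[C@](C)(OC(=O)c1c(C)cc(O[Si](C(C)C)(C(C)C)C(C)C)cc1O[Si](C(C)C)(C(C)C)C(C)C)C(O[Si](C)(C)C)=C2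
F4 | step 16 | methanesulfonate of aldol adduct 25 at the allylic carbinol | CC(=O)OC/C=C/C1=CC2=C(CO1)C(=O)[C@](C)(OC(=O)c1c(C)cc(O[Si](C(C)C)(C(C)C)C(C)C)cc1O[Si](C(C)C)(C(C)C)C(C)C)C(=O)C2C(OS(C)(=O)=O)/C=C/C1=CC2=C(CO1)C(=O)[C@](C)(OC(=O)c1c(C)cc(O[Si](C(C)C)(C(C)C)C(C)C)cc1O[Si](C(C)C)(C(C)C)C(C)C)[C@H](O)C2
F5 | step 2 | 2-hydroxy-2-methylcyclohexane-1,3-dione | CC1(O)C(=O)CCCC1=O
F6 | step 2 | 2-methyl-4,6-bis(triisopropylsilyloxy)benzoyl chloride | Cc1cc(O[Si](C(C)C)(C(C)C)C(C)C)cc(O[Si](C(C)C)(C(C)C)C(C)C)c1C(Cl)=O
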